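**Retrosynthetic overview**
- The strategy rests on the benzene ring of unit B (C-4a, C-5, C-6, C-7, C-8, C-8a). Its O-1 carbon C-8a and its aryloxy carbon C-5 are meta and flank C-4a, which carries the C-4/C-3/C-2 chain; C-6 and C-7 bear adjacent oxygens and C-8 is unsubstituted. This is the substitution pattern a vinylketene and an alkynyl ether deliver.
- Disconnections, backwards: three O-methyl groups (BBr3); the C3–C4 double bond of unit B (DDQ); the lactone O1–C2 bond; then the benzene ring of unit B across C8a–C4a, C5–C6 and C8–C8a, giving 2,3-dimethoxycyclobutenone and the alkynyl ether of isoscopoletin. The hindered diaryl ether is therefore made at an sp carbon before the ring exists.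
- Fragments: the ynol ether comes from isoscopoletin and a 1,1-dibromoalkene (copper C–O coupling, then elimination); the cyclobutenone comes from dimethyl squarate (hydride reduction, then radical deoxygenation).
- Ring order: both rings of unit A are bought with isoscopoletin; the benzene ring of unit B forms in step 6; the pyranone ring of unit B closes in step 7 and is dehydrogenated in step 8.

Key step: step 6

Assumption: the side-chain ester is carried as the tert-butyl ester (from purchasable tert-butyl 4-oxobutanoate), because the alkoxide that forms the ynol ether would exchange a methyl ester. Compounds 7, 8 and 11 are racemic; their stereocentres disappear and the target has none.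

**Step 1**
Reactants: 1 tert-butyl 4-oxobutanoate
Product: 2 tert-butyl 5,5-dibromopent-4-enoate
Conditions: CBr4, PPh3, CH2Cl2, 0 °C
Reagents that add atoms: carbon tetrabromide, BrC(Br)(Br)Br
Why: Ramirez (Corey–Fuchs) dibromo-olefination, in which the ylide Ph3P=CBr2 formed in the flask undergoes a Wittig reaction with the aldehyde while the tert-butyl ester is inert.

**Step 2**
Reactants: 2 tert-butyl 5,5-dibromopent-4-enoate; 3 isoscopoletin (6-hydroxy-7-methoxy-2H-chromen-2-one)
Product: 5 tert-butyl 5-[(7-methoxy-2-oxo-2H-chromen-6-yl)oxy]pent-4-ynoate, via bromo enol ether 4 (not isolated)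
Conditions: CuI (cat.), 2,2'-bipyridine (cat.), K3PO4, toluene, 110 °C; then t-BuOK, 1,4-dioxane, rt
Reagents that add atoms: none
Why: Copper-catalysed Ullmann-type vinylic C–O coupling of a phenol with a 1,1-dibromoalkene should replace the bromine trans to the chain, which leaves H and Br anti in the (Z)-bromo enol ether so that t-BuOK effects E2 loss of HBr to the aryl alkynyl ether, the tert-butyl ester resisting alkoxide exchange.

**Step 3**
Reactants: 6 dimethyl squarate (3,4-dimethoxycyclobut-3-ene-1,2-dione)
Product: 7 rac-4-hydroxy-2,3-dimethoxycyclobut-2-en-1-one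
Conditions: LiAlH(Ot-Bu)3, THF, –78 °C; pH 7 buffer
Reagents that add atoms: none
Why: 1,2-Reduction of one of the two equivalent carbonyl groups by a bulky hydride should stop at the hydroxycyclobutenone because the remaining carbonyl is a deactivated vinylogous ester, and the neutral work-up avoids acid-induced loss of methanol.

**Step 4**
Reactants: 7 rac-4-hydroxy-2,3-dimethoxycyclobut-2-en-1-one
Product: 8 rac-O-(2,3-dimethoxy-4-oxocyclobut-2-en-1-yl) O-phenyl carbonothioate
Conditions: PhOC(S)Cl, pyridine, DMAP (cat.), CH2Cl2, 0 °C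
Reagents that add atoms: O-phenyl chlorothionoformate, S=C(Cl)Oc1ccccc1
Why: DMAP-catalysed acylation of the secondary alcohol with an aryl chlorothionoformate (first stage of a Barton–McCombie deoxygenation), kept cold so that the allylic thionocarbonate does not undergo a [3,3] shift.

**Step 5**
Reactants: 8 rac-O-(2,3-dimethoxy-4-oxocyclobut-2-en-1-yl) O-phenyl carbonothioate
Product: 9 2,3-dimethoxycyclobut-2-en-1-one
Conditions: Bu3SnH, Et3B (cat.), air, toluene, rt
Reagents that add atoms: none
Why: Barton–McCombie radical deoxygenation, in which the ring radical is delocalised over C-4 and C-2 and hydrogen transfer from the hydridic Sn–H is expected at C-4, the less hindered and more electrophilic terminus (C-2 carries a methoxy donor), giving the tetrasubstituted alkene at a temperature below that of cyclobutenone ring opening.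

**Step 6**
Reactants: 9 2,3-dimethoxycyclobut-2-en-1-one; 5 tert-butyl 5-[(7-methoxy-2-oxo-2H-chromen-6-yl)oxy]pent-4-ynoate
Product: 14 tert-butyl 3-{6-hydroxy-3,4-dimethoxy-2-[(7-methoxy-2-oxo-2H-chromen-6-yl)oxy]phenyl}propanoate, via vinylketene 10 (not isolated), via vinylcyclobutenone 11 (not isolated), via dienylketene 12 (not isolated), via cyclohexadienone 13 (not isolated)
Conditions: toluene, 110 °C (9 added slowly), then 140 °C, sealed tube
Reagents that add atoms: none
Why: Proposed new method: heating should open 9 by 4π electrocyclic cleavage of its C1–C4 bond to vinylketene 10, whose carbonyl carbon is attacked by the oxygen-free alkyne carbon of 5 in a [2+2] cycloaddition to give 11; a second 4π opening gives dienylketene 12, which closes to cyclohexadienone 13 and tautomerises to phenol 14. The closest known reaction type is the Danheiser benzannulation of cyclobutenones with alkoxy- and siloxyalkynes; a 2,3-dialkoxycyclobutenone and an aryl alkynyl ether have not been used as partners, and that is the new element. The one ring closed, the benzene ring of unit B, forms by thermal disrotatory 6π electrocyclisation of 12 (bond C8–C8a), after C8a–C4a and C5–C6 are made in the [2+2] step. No stereocentre is created in 14, and the quaternary carbon of 11 is transient. The step needs regioselectivity in the ketene–alkyne addition, which the polarisation of the ynol ether secures: the oxygen lone pair makes the chain-bearing carbon nucleophilic toward the ketene carbonyl carbon, so the chain ends at C-4a and the aryloxy group at C-5 next to the former ketene α-carbon C-6. The aryl ynol ether has no hydrogen beta to oxygen for retro-ene loss of a ketene, the coumarin alkene of unit A is too electron-poor to intercept 10, and slow addition of 9 keeps 10 dilute so that it does not acylate the phenol formed.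

**Step 7**
Reactants: 14 tert-butyl 3-{6-hydroxy-3,4-dimethoxy-2-[(7-methoxy-2-oxo-2H-chromen-6-yl)oxy]phenyl}propanoate
Product: 15 6,7-dimethoxy-5-[(7-methoxy-2-oxo-2H-chromen-6-yl)oxy]-3,4-dihydro-2H-chromen-2-one
Conditions: p-TsOH·H2O (cat.), toluene, 110 °C
Reagents that add atoms: none
Why: Acid-mediated cleavage of the tert-butyl ester with loss of isobutene followed by acid-catalysed lactonisation of the 3-(2-hydroxyaryl)propanoic acid should close the six-membered aryl lactone, to which the diaryl ether and the coumarin of unit A are inert.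

**Step 8**
Reactants: 15 6,7-dimethoxy-5-[(7-methoxy-2-oxo-2H-chromen-6-yl)oxy]-3,4-dihydro-2H-chromen-2-one
Product: 16 6,7-dimethoxy-5-[(7-methoxy-2-oxo-2H-chromen-6-yl)oxy]-2H-chromen-2-one
Conditions: DDQ, 1,4-dioxane, 100 °C
Reagents that add atoms: none
Why: DDQ dehydrogenation by hydride abstraction from benzylic C-4 (the cation is stabilised by the para 7-methoxy group) and loss of the C-3 proton should give the conjugated coumarin, no free phenol being present to be oxidised.

**Step 9**
Reactants: 16 6,7-dimethoxy-5-[(7-methoxy-2-oxo-2H-chromen-6-yl)oxy]-2H-chromen-2-one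
Product: 17 6,7-dihydroxy-5-[(7-hydroxy-2-oxo-2H-chromen-6-yl)oxy]-2H-chromen-2-one (CNP0197949.0)
Conditions: BBr3, CH2Cl2, –78 °C → rt; then H2O
Reagents that add atoms: none
Why: Lewis-acid cleavage of the three aryl methyl ethers by BBr3 (bromide attacks the methyl group of the boron-complexed ether in an SN2 step) should leave the diaryl ether and both coumarin lactones intact, and the aqueous quench hydrolyses the aryl borates.

**Compound list**
1 | tert-butyl 4-oxobutanoate | CC(C)(C)OC(=O)CCC=O | starting material
2 | tert-butyl 5,5-dibromopent-4-enoate | CC(C)(C)OC(=O)CCC=C(Br)Br | intermediate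
3 | isoscopoletin (6-hydroxy-7-methoxy-2H-chromen-2-one) | COc1cc2oc(=O)ccc2cc1O | starting material
4 | tert-butyl (4Z)-5-bromo-5-[(7-methoxy-2-oxo-2H-chromen-6-yl)oxy]pent-4-enoate | CC(C)(C)OC(=O)CC/C=C(\Br)Oc1cc2ccc(=O)oc2cc1OC | intermediate
5 | tert-butyl 5-[(7-methoxy-2-oxo-2H-chromen-6-yl)oxy]pent-4-ynoate | CC(C)(C)OC(=O)CCC#COc1cc2ccc(=O)oc2cc1OC | intermediate
6 | dimethyl squarate (3,4-dimethoxycyclobut-3-ene-1,2-dione) | COC1=C(OC)C(=O)C1=O | starting material
7 | rac-4-hydroxy-2,3-dimethoxycyclobut-2-en-1-one | COC1=C(OC)C(=O)C1O | intermediate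
8 | rac-O-(2,3-dimethoxy-4-oxocyclobut-2-en-1-yl) O-phenyl carbonothioate | COC1=C(OC)C(=O)C1OC(=S)Oc1ccccc1 | intermediate
9 | 2,3-dimethoxycyclobut-2-en-1-one | COC1=C(OC)C(=O)C1 | intermediate
10 | 2,3-dimethoxybuta-1,3-dien-1-one | C=C(OC)C(OC)=C=O | intermediate
11 | rac-tert-butyl 3-{3-methoxy-3-(1-methoxyethenyl)-2-[(7-methoxy-2-oxo-2H-chromen-6-yl)oxy]-4-oxocyclobut-1-en-1-yl}propanoate | C=C(OC)C1(OC)C(=O)C(CCC(=O)OC(C)(C)C)=C1Oc1cc2ccc(=O)oc2cc1OC | intermediate
12 | tert-butyl (5Z)-6,7-dimethoxy-5-[(7-methoxy-2-oxo-2H-chromen-6-yl)oxy]-4-(oxomethylidene)octa-5,7-dienoate | O=C=C(CCC(=O)OC(C)(C)C)/C(Oc1cc2ccc(=O)oc2cc1OC)=C(OC)\C(OC)=C | intermediate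
13 | tert-butyl 3-{3,4-dimethoxy-2-[(7-methoxy-2-oxo-2H-chromen-6-yl)oxy]-6-oxocyclohexa-1,3-dien-1-yl}propanoate | O=C1CC(OC)=C(OC)C(Oc2cc3ccc(=O)oc3cc2OC)=C1CCC(=O)OC(C)(C)C | intermediate
14 | tert-butyl 3-{6-hydroxy-3,4-dimethoxy-2-[(7-methoxy-2-oxo-2H-chromen-6-yl)oxy]phenyl}propanoate | CC(C)(C)OC(=O)CCc1c(O)cc(OC)c(OC)c1Oc1cc2ccc(=O)oc2cc1OC | intermediate
15 | 6,7-dimethoxy-5-[(7-methoxy-2-oxo-2H-chromen-6-yl)oxy]-3,4-dihydro-2H-chromen-2-one | COc1cc2OC(=O)CCc2c(Oc2cc3ccc(=O)oc3cc2OC)c1OC | intermediate
16 | 6,7-dimethoxy-5-[(7-methoxy-2-oxo-2H-chromen-6-yl)oxy]-2H-chromen-2-one | COc1cc2oc(=O)ccc2c(Oc2cc3ccc(=O)oc3cc2OC)c1OC | intermediate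
17 | 6,7-dihydroxy-5-[(7-hydroxy-2-oxo-2H-chromen-6-yl)oxy]-2H-chromen-2-one (CNP0197949.0) | O=c1ccc2cc(Oc3c(O)c(O)cc4oc(=O)ccc34)c(O)cc2o1 | target

**Step count**
Total: 9 steps. Longest linear sequence: 7 steps (steps 3 to 9, from dimethyl squarate 6 to 17).

**Steps most likely to fail**

Step 6 (benzannulation). The alkoxy-stabilised cyclobutenone may not open below the temperature at which 5 degrades. The vinylketene may also dimerise, or acylate the phenol formed, faster than the weakly nucleophilic aryl ynol ether intercepts it. The fallback uses known chemistry, sets out from 3 and comes back at 16. Electrophilic bromination of isoscopoletin 3 ortho to its free hydroxyl (NBS, MeCN, 0 °C) should give 5-bromo-6-hydroxy-7-methoxy-2H-chromen-2-one F1. O-Methylation (MeI, K2CO3, acetone) gives 5-bromo-6,7-dimethoxy-2H-chromen-2-one F2. An Ullmann diaryl ether coupling of F2 with a second portion of 3 (CuI, picolinic acid, K3PO4, DMSO, 100 °C) then forms the C5–O bond of unit B directly and gives 16, which is demethylated as in step 9. The ether is made at a hindered sp2 carbon in this variant, so the coupling may need forcing conditions.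

Step 5 (deoxygenation). Hydrogen-atom transfer may go to the methoxy-bearing terminus of the delocalised ring radical, or thionocarbonate 8 may undergo an allylic [3,3] shift before it is reduced. The fallback sets out from 7 and comes back at 9. Acetylation (Ac2O, pyridine, DMAP, CH2Cl2, 0 °C) gives rac-2,3-dimethoxy-4-oxocyclobut-2-en-1-yl acetate F3. SmI2 (THF–MeOH, –78 °C) then cleaves the α-acetoxy ketone by two single-electron transfers, and methanol should protonate the samarium dienolate at its α-carbon under kinetic control. This reaches 9 by a polar pathway and not by a radical chain.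

Step 2 (ynol ether). The copper-catalysed C–O coupling may stall on the ortho-methoxy phenol or run on to the ketene acetal. The alkoxide elimination at room temperature may be accompanied by propargyl-to-allenyl isomerisation or by attack on the lactone. The fallback sets out from 3 and comes back at 5. Williamson alkylation of 3 with tert-butyl 5-bromo-4-oxopentanoate (K2CO3, acetone) gives tert-butyl 5-[(7-methoxy-2-oxo-2H-chromen-6-yl)oxy]-4-oxopentanoate F4. Enolisation at the aryloxy-bearing methylene and O-triflation (LiHMDS, PhNTf2, THF, –78 °C) gives tert-butyl (4Z)-5-[(7-methoxy-2-oxo-2H-chromen-6-yl)oxy]-4-{[(trifluoromethyl)sulfonyl]oxy}pent-4-enoate F5. Anti-elimination of triflic acid (t-BuOK, THF, –78 °C) then gives 5; the C–O bond is made by alkylation and the alkyne at low temperature.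

**Further compounds**
F1 | step 6 | 5-bromo-6-hydroxy-7-methoxy-2H-chromen-2-one | COc1cc2oc(=O)ccc2c(Br)c1O
F2 | step 6 | 5-bromo-6,7-dimethoxy-2H-chromen-2-one | COc1cc2oc(=O)ccc2c(Br)c1OC
F3 | step 5 | rac-2,3-dimethoxy-4-oxocyclobut-2-en-1-yl acetate | CC(=O)OC1C(=O)C(OC)=C1OC
F4 | step 2 | tert-butyl 5-[(7-methoxy-2-oxo-2H-chromen-6-yl)oxy]-4-oxopentanoate | CC(C)(C)OC(=O)CCC(=O)COc1cc2ccc(=O)oc2cc1OC
F5 | step 2 | tert-butyl (4Z)-5-[(7-methoxy-2-oxo-2H-chromen-6-yl)oxy]-4-{[(trifluoromethyl)sulfonyl]oxy}pent-4-enoate | CC(C)(C)OC(=O)CC/C(OS(=O)(=O)C(F)(F)F)=C/Oc1cc2ccc(=O)oc2cc1OC
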